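**Retrosynthetic overview**
- No ring is built: rings A, B and C and the C2 stereocentre of the target are bought intact as (2S)-naringenin, leaving only two prenyl groups to attach.
- The C8–prenyl bond is disconnected by a tandem aromatic Claisen/Cope rearrangement (two [3,3] shifts, net para-Claisen) back to a 5-O-prenyl ether; Eu(fod)3 chelated between C4=O and O5 triggers it.
- Both O-prenyl ethers (4' and 5) come from one double Mitsunobu etherification with prenol under neutral conditions.
- The most acidic phenol (7-OH) is masked first as a triisopropylsilyl ether and freed with buffered fluoride in the rearrangement flask.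
- Forward order: 7-O-silylation, then 4',5-bis-O-prenylation, then Claisen–Cope and desilylation.

Assumption: (2S)-naringenin is bought as the single enantiomer (it is also the aglycone of the cheap citrus glycoside naringin) and its ee is checked by chiral HPLC before use.

**Step 1**
Reactants: 1 (2S)-naringenin [(2S)-5,7-dihydroxy-2-(4-hydroxyphenyl)chroman-4-one]; 2 triisopropylsilyl chloride
Product: 3 (2S)-7-O-(triisopropylsilyl)naringenin
Conditions: TIPSCl (1.05 equiv), imidazole (2.2 equiv), DMF, 0 °C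
Reagents that add atoms: triisopropylsilyl chloride (compound 2), CC(C)[Si](Cl)(C(C)C)C(C)C
Why: Regioselective O-silylation: 7-OH is a vinylogous acid para to the C4 carbonyl (pKa about 7.5 against about 10 for 4'-OH, while 5-OH is locked in a hydrogen bond), so one equivalent of the bulky silyl chloride caps it first, and the cold, weakly basic medium leaves C2 untouched.

**Step 2**
Reactants: 3 (2S)-7-O-(triisopropylsilyl)naringenin; 4 3-methylbut-2-en-1-ol (prenol)
Product: 6 (2S)-4',5-di-O-prenyl-7-O-(triisopropylsilyl)naringenin, via mono-prenyl ether 5 (not isolated)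
Conditions: prenol (2.6 equiv), PPh3 (2.6 equiv), DIAD (2.6 equiv), THF, 0 °C to rt
Reagents that add atoms: 3-methylbut-2-en-1-ol (compound 4), CC(C)=CCO
Why: Double Mitsunobu etherification (SN2 at the primary allylic carbon, so no allylic transposition) alkylates 4'-OH and then the chelated 5-OH under neutral conditions, which avoids the base-induced retro-oxa-Michael opening of ring C that would racemise C2; the bulky silyl ether resists silyl transfer.

**Step 3**
Reactants: 6 (2S)-4',5-di-O-prenyl-7-O-(triisopropylsilyl)naringenin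
Product: 10 (2S)-8-prenyl-4'-O-prenylnaringenin, via Claisen dienone 7 (not isolated), via Cope dienone 8 (not isolated), via silyl ether 9 (not isolated)
Conditions: Eu(fod)3 (10 mol %), CHCl3, 60 °C; then evaporate, TBAF/AcOH (1:1, 1.5 equiv), THF, 0 °C
Reagents that add atoms: none
Why: Chelation of the trivalent europium complex (fod = 6,6,7,7,8,8,8-heptafluoro-2,2-dimethyl-3,5-octanedionate) between C4=O and O5 accelerates an aromatic Claisen [3,3] shift of only the 5-O-prenyl group to C6, a Cope [3,3] shift then relays it to C8 as a normal prenyl group before enolisation (Claisen–Cope rearrangement), the unchelated 4'-O-prenyl ether and C2 are not involved, and acetic-acid-buffered fluoride finally cleaves the aryl Si–O bond without a free basic phenoxide.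

**Compound list**
1 | (2S)-naringenin, (2S)-5,7-dihydroxy-2-(4-hydroxyphenyl)chroman-4-one | Oc1ccc([C@@H]2CC(=O)c3c(O)cc(O)cc3O2)cc1 | starting material
2 | triisopropylsilyl chloride | CC(C)[Si](Cl)(C(C)C)C(C)C | starting material
3 | (2S)-5-hydroxy-2-(4-hydroxyphenyl)-7-[(triisopropylsilyl)oxy]chroman-4-one | Oc1ccc([C@@H]2CC(=O)c3c(O)cc(O[Si](C(C)C)(C(C)C)C(C)C)cc3O2)cc1 | intermediate
4 | 3-methylbut-2-en-1-ol (prenol) | CC(C)=CCO | starting material
5 | (2S)-5-hydroxy-2-[4-(3-methylbut-2-enyloxy)phenyl]-7-[(triisopropylsilyl)oxy]chroman-4-one | CC(C)=CCOc1ccc([C@@H]2CC(=O)c3c(O)cc(O[Si](C(C)C)(C(C)C)C(C)C)cc3O2)cc1 | intermediate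
6 | (2S)-5-(3-methylbut-2-enyloxy)-2-[4-(3-methylbut-2-enyloxy)phenyl]-7-[(triisopropylsilyl)oxy]chroman-4-one | CC(C)=CCOc1ccc([C@@H]2CC(=O)c3c(OCC=C(C)C)cc(O[Si](C(C)C)(C(C)C)C(C)C)cc3O2)cc1 | intermediate
7 | (2S)-6-(2-methylbut-3-en-2-yl)-2-[4-(3-methylbut-2-enyloxy)phenyl]-7-[(triisopropylsilyl)oxy]-2,3-dihydrochromene-4,5(6H)-dione, both C6 epimers, transient | CC(C)=CCOc1ccc([C@@H]2CC(=O)C3=C(O2)C=C(O[Si](C(C)C)(C(C)C)C(C)C)C(C(C)(C)C=C)C3=O)cc1 | intermediate
8 | (2S)-8-(3-methylbut-2-enyl)-2-[4-(3-methylbut-2-enyloxy)phenyl]-7-[(triisopropylsilyl)oxy]-2,3-dihydrochromene-4,5(8H)-dione, both C8 epimers, transient | CC(C)=CCOc1ccc([C@@H]2CC(=O)C3=C(O2)C(CC=C(C)C)C(O[Si](C(C)C)(C(C)C)C(C)C)=CC3=O)cc1 | intermediate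
9 | (2S)-5-hydroxy-8-(3-methylbut-2-enyl)-2-[4-(3-methylbut-2-enyloxy)phenyl]-7-[(triisopropylsilyl)oxy]chroman-4-one | CC(C)=CCOc1ccc([C@@H]2CC(=O)c3c(O)cc(O[Si](C(C)C)(C(C)C)C(C)C)c(CC=C(C)C)c3O2)cc1 | intermediate
10 | (2S)-5,7-dihydroxy-8-(3-methylbut-2-enyl)-2-[4-(3-methylbut-2-enyloxy)phenyl]chroman-4-one (CNP0558191.1) | CC(C)=CCOc1ccc([C@@H]2CC(=O)c3c(O)cc(O)c(CC=C(C)C)c3O2)cc1 | target

**Totals**
Total step count: 3. Longest linear sequence: 3 steps (1 to 3 to 6 to 10).

**Steps most likely to fail, with fallbacks**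

Step 3 is the most likely to fail. Dienone 7 can tautomerise to the 6-(1,1-dimethylallyl) phenol instead of undergoing the Cope shift, giving the wrong regioisomer; this isomer is expected as a by-product in any case and is removed by chromatography. The bulky 7-O-silyl group may also slow attack at C8. The fallback forms the C8–prenyl bond by a single ortho-Claisen shift from O7 and needs no protecting group. It sets out from 1 and comes back to the route at 10. Compound 1 is treated with tert-butyl 2-methylbut-3-en-2-yl carbonate (1.05 equiv) and Pd(PPh3)4 (zerovalent palladium, 3 mol %) in THF at 0 °C. This decarboxylative allylic etherification puts the branched group on the most acidic phenol and gives (2S)-7-O-(2-methylbut-3-en-2-yl)naringenin F8. A Mitsunobu reaction with 1.1 equiv of 4 (PPh3, DIAD, THF, 0 °C) etherifies 4'-OH and gives (2S)-7-O-(2-methylbut-3-en-2-yl)-4'-O-prenylnaringenin F9. Warming F9 in toluene at 80–100 °C rearranges the tertiary allyl ether, far below the temperature at which the primary 4'-O-prenyl ether reacts, and delivers a normal prenyl group to C8, giving 10. The C6-prenyl isomer forms alongside and must be separated; the C8/C6 ratio is the weak point of this fallback.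

Step 2 is the next most likely to fail. The chelated 5-OH, made less acidic by the silyloxy donor at C7, may not etherify, so the reaction stops at 5. The fallback swaps the 7-O group for an electron-withdrawing acetate, the substitution pattern under which 5-OH is acidic enough for Mitsunobu coupling. It sets out from 5 and comes back at 10. TBAF/AcOH in THF at 0 °C converts 5 into (2S)-4'-O-prenylnaringenin F4. Ac2O (1.05 equiv) in pyridine at 0 °C acylates only the unchelated 7-OH and gives (2S)-7-O-acetyl-4'-O-prenylnaringenin F5. Mitsunobu coupling with 4 (PPh3, DIAD, THF) gives (2S)-7-O-acetyl-4',5-di-O-prenylnaringenin F6. Eu(fod)3 (10 mol %) in CHCl3 at 60 °C gives (2S)-7-O-acetyl-8-prenyl-4'-O-prenylnaringenin F7. Brief ammonolysis (NH3 in MeOH, 0 °C) gives 10, with ee checked by chiral HPLC because this last operation is mildly basic.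

Step 1 is the third risk. The mono-silylation may give mixtures of 7-O-, 4'-O- and bis-silyl ethers. The fallback masks 7-OH by a pKa-controlled Mitsunobu mono-alkylation instead. It sets out from 1 and comes back at 10. Allyl alcohol (1.05 equiv), PPh3 and DIAD in THF at 0 °C give (2S)-7-O-allylnaringenin F1. Double Mitsunobu coupling with 4 as in step 2 gives (2S)-7-O-allyl-4',5-di-O-prenylnaringenin F2. Eu(fod)3 (10 mol %) in CHCl3 at 60 °C rearranges only the chelated 5-O-prenyl group and gives (2S)-7-O-allyl-8-prenyl-4'-O-prenylnaringenin F3. Pd(PPh3)4 (zerovalent palladium, 5 mol %) with morpholine in THF at rt removes the unsubstituted allyl group much faster than the trisubstituted prenyl ether and gives 10.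

**Further compounds**
F1 | step 1 | (2S)-7-O-allylnaringenin | Oc1ccc([C@@H]2CC(=O)c3c(O)cc(OCC=C)cc3O2)cc1
F2 | step 1 | (2S)-7-O-allyl-4',5-di-O-prenylnaringenin | CC(C)=CCOc1ccc([C@@H]2CC(=O)c3c(OCC=C(C)C)cc(OCC=C)cc3O2)cc1
F3 | step 1 | (2S)-7-O-allyl-8-prenyl-4'-O-prenylnaringenin | CC(C)=CCOc1ccc([C@@H]2CC(=O)c3c(O)cc(OCC=C)c(CC=C(C)C)c3O2)cc1
F4 | step 2 | (2S)-4'-O-prenylnaringenin | CC(C)=CCOc1ccc([C@@H]2CC(=O)c3c(O)cc(O)cc3O2)cc1
F5 | step 2 | (2S)-7-O-acetyl-4'-O-prenylnaringenin | CC(C)=CCOc1ccc([C@@H]2CC(=O)c3c(O)cc(OC(C)=O)cc3O2)cc1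
F6 | step 2 | (2S)-7-O-acetyl-4',5-di-O-prenylnaringenin | CC(C)=CCOc1ccc([C@@H]2CC(=O)c3c(OCC=C(C)C)cc(OC(C)=O)cc3O2)cc1
F7 | step 2 | (2S)-7-O-acetyl-8-prenyl-4'-O-prenylnaringenin | CC(C)=CCOc1ccc([C@@H]2CC(=O)c3c(O)cc(OC(C)=O)c(CC=C(C)C)c3O2)cc1
F8 | step 3 | (2S)-7-O-(2-methylbut-3-en-2-yl)naringenin | Oc1ccc([C@@H]2CC(=O)c3c(O)cc(OC(C)(C)C=C)cc3O2)cc1
F9 | step 3 | (2S)-7-O-(2-methylbut-3-en-2-yl)-4'-O-prenylnaringenin | CC(C)=CCOc1ccc([C@@H]2CC(=O)c3c(O)cc(OC(C)(C)C=C)cc3O2)cc1
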